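**Retrosynthetic overview**
- The target is a depside: ring A (2-hydroxy-4-methoxy-6-pentylbenzoyl) is ester-linked to O-4' of ring B (2-methoxy-6-pentylbenzoic acid). The free acid is unmasked last by hydrogenolysis of a benzyl ester.
- The strategy rests on ring A. Its C1 (bearing the ester carbonyl) and C6 (bearing the pentyl chain) are C2 and C3 of an oct-2-ynoate, and C2(OH)–C3–C4(OMe)–C5 is a 1,1,3-trioxygenated butadiene.
- Ring A is therefore formed last, by [4+2] benzannulation of aryl oct-2-ynoate 7 with bis-silyl vinylketene acetal 13 (new bonds C1–C2 and C5–C6), followed by loss of trimethylsilanol.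
- Ring B is taken intact from olivetolic acid: benzyl ester, 4-O-allyl, 2-O-methyl, deallylation, then esterification with oct-2-ynoic acid.
- Diene 13 comes from methyl (E)-3-methoxybut-2-enoate by saponification, O-silylation, and γ-deprotonation/O-silylation.

Key step: step 9

Remark: the target has no stereocentre and no stereogenic double bond, so it is achiral and no enantiocontrol is needed. The only stereo-element in the route, the E double bond of the crotonate, disappears in diene 13.

**Route**

Step 1
Reactants: 1 olivetolic acid (2,4-dihydroxy-6-pentylbenzoic acid)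
Product: 2 benzyl 2,4-dihydroxy-6-pentylbenzoate
Conditions: BnBr (1.05 equiv), KHCO3, DMF, rt
Reagents that add atoms: benzyl bromide, BrCc1ccccc1
Why: SN2 O-alkylation of the carboxylate, where bicarbonate ionises only the acid and not the phenols, and room temperature avoids decarboxylation of the β-resorcylic acid.

Step 2
Reactants: 2 benzyl 2,4-dihydroxy-6-pentylbenzoate
Product: 3 benzyl 4-(allyloxy)-2-hydroxy-6-pentylbenzoate
Conditions: allyl bromide (1.1 equiv), K2CO3 (1.1 equiv), acetone, reflux
Reagents that add atoms: allyl bromide, C=CCBr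
Why: Williamson etherification that should be selective for the 4-OH, because the 2-OH is hydrogen-bonded to the ester carbonyl and is less acidic and less nucleophilic.

Step 3
Reactants: 3 benzyl 4-(allyloxy)-2-hydroxy-6-pentylbenzoate
Product: 4 benzyl 4-(allyloxy)-2-methoxy-6-pentylbenzoate
Conditions: MeI (excess), K2CO3, DMF, 50 °C
Reagents that add atoms: iodomethane, CI
Why: Williamson methylation of the chelated phenol under more forcing conditions, which the 2,6-disubstituted benzyl ester and the allyl ether tolerate (far below Claisen rearrangement temperature).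

Step 4
Reactants: 4 benzyl 4-(allyloxy)-2-methoxy-6-pentylbenzoate
Product: 5 benzyl 4-hydroxy-2-methoxy-6-pentylbenzoate
Conditions: Pd(PPh3)4 (cat.), morpholine, THF, rt
Reagents that add atoms: none
Why: Tsuji–Trost deallylation, in which Pd(0) ionises the allyl aryl ether and morpholine traps the π-allyl fragment; the benzyl ester is inert in the absence of hydrogen.

Step 5
Reactants: 5 benzyl 4-hydroxy-2-methoxy-6-pentylbenzoate; 6 oct-2-ynoic acid
Product: 7 benzyl 2-methoxy-4-(oct-2-ynoyloxy)-6-pentylbenzoate
Conditions: DCC, DMAP (5 mol %), CH2Cl2, 0 °C to rt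
Reagents that add atoms: none
Why: Steglich esterification of an unhindered, fairly acidic phenol, a standard way to aryl alk-2-ynoates, with low temperature and little DMAP to limit conjugate addition to the triple bond.

Step 6
Reactants: 8 methyl (E)-3-methoxybut-2-enoate
Product: 10 (E)-3-methoxybut-2-enoic acid, via sodium (E)-3-methoxybut-2-enoate 9 (not isolated)
Conditions: NaOH, H2O/MeOH, reflux; then HCl, 0 °C, to pH 3, filter at once
Reagents that add atoms: sodium hydroxide, [Na+].[OH-]
Why: Saponification of the vinylogous carbonate ester, with cold and brief acidification to spare the acid-labile enol ether; the E geometry is the stable one and is kept.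

Step 7
Reactants: 10 (E)-3-methoxybut-2-enoic acid
Product: 11 trimethylsilyl (E)-3-methoxybut-2-enoate
Conditions: TMSCl, Et3N, Et2O, 0 °C to rt; filter, distil
Reagents that add atoms: chlorotrimethylsilane, C[Si](C)(C)Cl
Why: O-silylation of the carboxylate gives the silyl ester that carries the first of the two silyloxy groups of the ketene acetal.

Step 8
Reactants: 11 trimethylsilyl (E)-3-methoxybut-2-enoate
Product: 13 3-methoxy-1,1-bis(trimethylsilyloxy)buta-1,3-diene, via lithium 3-methoxy-1-(trimethylsilyloxy)buta-1,3-dien-1-olate 12 (not isolated)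
Conditions: LDA, THF, −78 °C; then TMSCl, −78 °C to rt; filter under argon, bulb-to-bulb distil, use at once
Reagents that add atoms: chlorotrimethylsilane, C[Si](C)(C)Cl
Why: Vinylogous (γ) deprotonation of the methyl group cis to the carbonyl, then O-silylation of the dienolate, as in the making of bis(silyl) ketene acetals from silyl esters and of Brassard-type dienes from 3-methoxycrotonates.

Step 9
Reactants: 7 benzyl 2-methoxy-4-(oct-2-ynoyloxy)-6-pentylbenzoate; 13 3-methoxy-1,1-bis(trimethylsilyloxy)buta-1,3-diene
Product: 16 benzyl 4-[(2-hydroxy-4-methoxy-6-pentylbenzoyl)oxy]-2-methoxy-6-pentylbenzoate, via cyclohexa-1,4-diene cycloadduct 14 (not isolated), via aryl trimethylsilyl ether 15 (not isolated)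
Conditions: 13 (2 equiv), toluene, 110 °C, sealed tube; then 1 M HCl, THF, rt
Reagents that add atoms: none
Why: An asynchronous normal-demand Diels–Alder reaction in which the electron-rich CH2 terminus of the diene bonds to the pentyl-bearing β-carbon of the ynoate (C5–C6 of ring A) and the ketene-acetal carbon to the α-carbon (C1–C2); a stepwise Michael addition followed by closure of the allenoate onto the silyloxy-stabilised cation would give the same adduct 14. The closest known reaction type is the cycloaddition/aromatisation of 1,1,3-trioxygenated vinylketene acetals with acetylenic esters to give resorcylates. Ring A is closed as a six-membered carbocycle in the intermolecular [4+2] mode, and 14 aromatises by 1,4-elimination of trimethylsilanol (OSiMe3 from C2, H from C5) to silyl ether 15, which dilute acid cleaves to the phenol. No stereocentre is formed. The step needs head-to-tail regiochemistry, which the matched polarisation of the ketene-acetal diene and the ynoate secures, the aryl ester making the alkyne more electrophilic than an alkyl ester would. Because both acetal oxygens carry silicon, the oxygen that stays on C2 must end as the free hydroxyl, while the C4 methyl ether comes in with the diene; the hindered benzyl ester is a spectator.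

Step 10
Reactants: 16 benzyl 4-[(2-hydroxy-4-methoxy-6-pentylbenzoyl)oxy]-2-methoxy-6-pentylbenzoate
Product: 17 2'-O-methylperlatolic acid
Conditions: H2 (1 atm), 10% Pd/C, EtOAc, rt
Reagents that add atoms: none
Why: Hydrogenolysis of the benzyl ester, the usual last step of depside syntheses, which leaves the aryl ester, methyl ethers and phenol untouched.

**Compound list**

1 | olivetolic acid (2,4-dihydroxy-6-pentylbenzoic acid) | CCCCCc1cc(O)cc(O)c1C(=O)O | starting material
2 | benzyl 2,4-dihydroxy-6-pentylbenzoate | CCCCCc1cc(O)cc(O)c1C(=O)OCc1ccccc1 | intermediate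
3 | benzyl 4-(allyloxy)-2-hydroxy-6-pentylbenzoate | CCCCCc1cc(OCC=C)cc(O)c1C(=O)OCc1ccccc1 | intermediate
4 | benzyl 4-(allyloxy)-2-methoxy-6-pentylbenzoate | CCCCCc1cc(OCC=C)cc(OC)c1C(=O)OCc1ccccc1 | intermediate
5 | benzyl 4-hydroxy-2-methoxy-6-pentylbenzoate | CCCCCc1cc(O)cc(OC)c1C(=O)OCc1ccccc1 | intermediate
6 | oct-2-ynoic acid | CCCCCC#CC(=O)O | starting material
7 | benzyl 2-methoxy-4-(oct-2-ynoyloxy)-6-pentylbenzoate | CCCCCC#CC(=O)Oc1cc(CCCCC)c(C(=O)OCc2ccccc2)c(OC)c1 | intermediate
8 | methyl (E)-3-methoxybut-2-enoate | CO/C(C)=C/C(=O)OC | starting material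
9 | sodium (E)-3-methoxybut-2-enoate (not isolated) | CO/C(C)=C/C(=O)[O-].[Na+] | intermediate
10 | (E)-3-methoxybut-2-enoic acid | CO/C(C)=C/C(=O)O | intermediate
11 | trimethylsilyl (E)-3-methoxybut-2-enoate | CO/C(C)=C/C(=O)O[Si](C)(C)C | intermediate
12 | lithium 3-methoxy-1-(trimethylsilyloxy)buta-1,3-dien-1-olate (not isolated) | C=C(OC)C=C([O-])O[Si](C)(C)C.[Li+] | intermediate
13 | 3-methoxy-1,1-bis(trimethylsilyloxy)buta-1,3-diene | C=C(OC)C=C(O[Si](C)(C)C)O[Si](C)(C)C | intermediate
14 | benzyl 2-methoxy-4-{[4-methoxy-2-pentyl-6,6-bis(trimethylsilyloxy)cyclohexa-1,4-diene-1-carbonyl]oxy}-6-pentylbenzoate (cycloadduct, not isolated) | CCCCCC1=C(C(=O)Oc2cc(CCCCC)c(C(=O)OCc3ccccc3)c(OC)c2)C(O[Si](C)(C)C)(O[Si](C)(C)C)C=C(OC)C1 | intermediate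
15 | benzyl 2-methoxy-4-{[4-methoxy-2-pentyl-6-(trimethylsilyloxy)benzoyl]oxy}-6-pentylbenzoate (not isolated) | CCCCCc1cc(OC)cc(O[Si](C)(C)C)c1C(=O)Oc1cc(CCCCC)c(C(=O)OCc2ccccc2)c(OC)c1 | intermediate
16 | benzyl 4-[(2-hydroxy-4-methoxy-6-pentylbenzoyl)oxy]-2-methoxy-6-pentylbenzoate | CCCCCc1cc(OC)cc(O)c1C(=O)Oc1cc(CCCCC)c(C(=O)OCc2ccccc2)c(OC)c1 | intermediate
17 | 2'-O-methylperlatolic acid | CCCCCc1cc(OC)cc(O)c1C(=O)Oc1cc(CCCCC)c(C(=O)O)c(OC)c1 | target

**Step count**

Total: 10 steps. Longest linear sequence: 7 steps (steps 1, 2, 3, 4, 5, 9, 10 from olivetolic acid); the diene branch is steps 6, 7, 8.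

**Steps most likely to fail**

1. Step 9. The β-alkyl ynoate may add too slowly, so that the diene decomposes or hydrolyses on long heating, or the diene may attack the aryl ester carbonyl instead of the alkyne. The fallback builds ring A from olivetolic acid and forms the depside ester bond directly; it sets out from 2 and 5 and returns at 16. Selective 4-O-methylation of 2 (MeI 1 equiv, K2CO3, acetone, reflux) should give benzyl 2-hydroxy-4-methoxy-6-pentylbenzoate F1. Hydrogenolysis (H2, Pd/C, EtOAc) should give 2-hydroxy-4-methoxy-6-pentylbenzoic acid F2. Condensation of F2 with phenol 5 by trifluoroacetic anhydride in toluene at rt, through 2-hydroxy-4-methoxy-6-pentylbenzoic trifluoroacetic anhydride F3 (not isolated), is the classical depside esterification and should give 16.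

2. Step 8. γ-Deprotonation may be incomplete, silylation may go to carbon instead of oxygen, or the very moisture-sensitive bis-silyl ketene acetal may hydrolyse during isolation. The fallback uses a mixed methyl silyl vinylketene acetal made in one operation from the ester; it sets out from 8 (with 7) and returns at 15, so steps 6 and 7 are not needed. Ester 8 is deprotonated with LDA (THF, −78 °C) to lithium 1,3-dimethoxybuta-1,3-dien-1-olate F4 (not isolated), which TMSCl silylates to 1,3-dimethoxy-1-(trimethylsilyloxy)buta-1,3-diene F5 (E/Z mixture at the acetal). Heating F5 with 7 in toluene should give benzyl 2-methoxy-4-{[4,6-dimethoxy-2-pentyl-6-(trimethylsilyloxy)cyclohexa-1,4-diene-1-carbonyl]oxy}-6-pentylbenzoate F6 (racemic, not isolated). F6 is expected to aromatise mainly by loss of methanol to silyl ether 15, which the acid work-up of step 9 turns into 16. Any 2-O-methyl product from the competing loss of silanol would be removed by chromatography.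

3. Step 5. DMAP or the phenol may add in conjugate fashion to the activated ynoate, and the O-acylisourea may rearrange to the N-acylurea. The fallback uses a preformed acid chloride without a nucleophilic catalyst; it sets out from 6 (with 5) and returns at 7. Acid 6 is converted with oxalyl chloride and catalytic DMF in CH2Cl2 (0 °C to rt) into oct-2-ynoyl chloride F7, which acylates phenol 5 in CH2Cl2 with 2,6-lutidine at −20 °C to give 7.

**Further compounds**

F1 | step 9 | benzyl 2-hydroxy-4-methoxy-6-pentylbenzoate | CCCCCc1cc(OC)cc(O)c1C(=O)OCc1ccccc1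
F2 | step 9 | 2-hydroxy-4-methoxy-6-pentylbenzoic acid | CCCCCc1cc(OC)cc(O)c1C(=O)O
F3 | step 9 | 2-hydroxy-4-methoxy-6-pentylbenzoic trifluoroacetic anhydride | CCCCCc1cc(OC)cc(O)c1C(=O)OC(=O)C(F)(F)F
F4 | step 8 | lithium 1,3-dimethoxybuta-1,3-dien-1-olate | C=C(OC)C=C([O-])OC.[Li+]
F5 | step 8 | 1,3-dimethoxy-1-(trimethylsilyloxy)buta-1,3-diene | C=C(OC)C=C(OC)O[Si](C)(C)C
F6 | step 8 | benzyl 2-methoxy-4-{[4,6-dimethoxy-2-pentyl-6-(trimethylsilyloxy)cyclohexa-1,4-diene-1-carbonyl]oxy}-6-pentylbenzoate | CCCCCC1=C(C(=O)Oc2cc(CCCCC)c(C(=O)OCc3ccccc3)c(OC)c2)C(OC)(O[Si](C)(C)C)C=C(OC)C1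
F7 | step 5 | oct-2-ynoyl chloride | CCCCCC#CC(=O)Cl
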